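## Retrosynthetic overview
1. Cα–Br comes from SN2 inversion of an (S)-chlorohydrin. The C2–Cα bond comes from a Ni/Cr coupling of a ring alkenyl iodide with chloroacetaldehyde.
2. C1–OAc comes from hydride addition anti to the C5 bromine of 5-bromo-2-iodo-4,4-dimethylcyclohex-2-enone, followed by acetylation in the same flask.
3. The six-membered ring and C5–Br come from a one-carbon ring expansion of a 1-siloxybicyclo[3.1.0]hex-2-ene. The shared C1–C5 bond breaks, and Br is transferred enantioselectively to the C5 radical.
4. The bicycle comes from CH2 transfer to the silyl dienol ether of 2-iodo-4,4-dimethylcyclopent-2-enone, which is made from 4,4-dimethylcyclopent-2-enone.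
5. Ring order: purchased five-membered ring, then fused cyclopropane, then the single six-membered ring of the target.

**Atom labels (target numbering throughout):** C1 (OAc), C2 (side chain), C3 (=CH), C4 (CMe2), C5 (CHBr), C6 (CH2); Cα = CHBr and Cβ = CH2Cl of the side chain.

**Ligand A** = Ph-pybox, 2,6-bis(4-phenyl-4,5-dihydro-1,3-oxazol-2-yl)pyridine.

**Ligand B** = N-{2-[(4S)-4-isopropyl-4,5-dihydro-1,3-oxazol-2-yl]-6-methylphenyl}methanesulfonamide.

**Assumption:** in step 6 the ligand antipode named is taken to give the drawn configuration; if the sense of induction is opposite, the commercial mirror-image ligand is used. For step 4, both enantiomers of ligand A are commercial.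

## Route

Step 1
Reactants: 1 4,4-dimethylcyclopent-2-en-1-one
Product: 2 2-iodo-4,4-dimethylcyclopent-2-en-1-one
Conditions: I2 (1.5 equiv), pyridine/CH2Cl2 1:1, 0 °C to rt
Reagents that add atoms: iodine, II
Why: Johnson-type α-iodination, in which pyridine adds reversibly to C3, the enolate is iodinated at C2 and E1cB loss of pyridine restores the enone; this sequence is established for 4,4-disubstituted cycloalkenones and forms no stereocentre.

Step 2
Reactants: 2 2-iodo-4,4-dimethylcyclopent-2-en-1-one
Product: 3 [(5-iodo-3,3-dimethylcyclopenta-1,4-dien-1-yl)oxy]trimethylsilane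
Conditions: TMSOTf (1.2 equiv), Et3N (1.5 equiv), Et2O, 0 °C; pentane extraction, used crude
Reagents that add atoms: trimethylsilyl trifluoromethanesulfonate, C[Si](C)(C)OS(=O)(=O)C(F)(F)F
Why: Soft enolisation with silyl triflate and amine gives a single cross-conjugated silyl dienol ether because C5 carries the only enolisable hydrogens, and the quaternary C4 blocks 1,5-hydrogen shifts and slows cyclopentadiene dimerisation.

Step 3
Reactants: 3 [(5-iodo-3,3-dimethylcyclopenta-1,4-dien-1-yl)oxy]trimethylsilane
Product: 4 racemic cis-fused [(2-iodo-4,4-dimethylbicyclo[3.1.0]hex-2-en-1-yl)oxy]trimethylsilane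
Conditions: Et2Zn (2 equiv), CH2I2 (2 equiv), Et2O/hexane, 0 °C to rt; pyridine quench
Reagents that add atoms: diiodomethane, ICI
Why: In this Furukawa-modified Simmons–Smith cyclopropanation the electrophilic zinc carbenoid picks the electron-rich enol ether bond C1=C5 over the iodine-deactivated C2=C3 bond, and the racemic outcome is harmless because both new stereocentres are erased in step 4.

Step 4
Reactants: 4 racemic cis-fused [(2-iodo-4,4-dimethylbicyclo[3.1.0]hex-2-en-1-yl)oxy]trimethylsilane
Product: 7 (5S)-5-bromo-2-iodo-4,4-dimethylcyclohex-2-en-1-one, via iron cyclopropoxide 5 (not isolated), via ring-expanded C5 radical 6 (not isolated)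
Conditions: FeBr3 (2.2 equiv) premixed with ligand A (2.4 equiv, enantiomer chosen for the configuration of 7), CH2Cl2 (0.2 M), 4 Å MS, −40 °C; cold pH 7 buffer, short silica plug, used at once
Reagents that add atoms: iron tribromide (used as its 1:1 complex with ligand A), Br[Fe](Br)Br
Why: Proposed new method: an enantioselective, bromide-delivering version of the Saegusa ring expansion, in which FeBr3 held by the tridentate ligand A swaps one bromide for the silyl ether oxygen of 4 (Me3SiBr leaves) to give the trivalent iron cyclopropoxide 5, inner-sphere electron transfer to iron then breaks the shared, most substituted C1–C5 bond rather than C1–C6 so that the five-membered ring grows to the six-membered enone radical 6 and both stereocentres of racemic 4 vanish, and a second molecule of the chiral Fe–Br complex, the only bromine-atom donor in the flask, hands Br to the face of the planar C5 radical that keeps the bulky CMe2 flank away from the ligand phenyl groups, with the chosen ligand enantiomer setting C5 as S; the closest known reaction types are the racemic FeCl3 ring expansion of 1-siloxybicyclo[n.1.0]alkanes to 3-chlorocycloalkanones and iron–bis(oxazoline)-catalysed enantioselective chlorine or azide transfer to carbon radicals.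

Step 5
Reactants: 7 (5S)-5-bromo-2-iodo-4,4-dimethylcyclohex-2-en-1-one
Product: 9 (1R,5S)-5-bromo-2-iodo-4,4-dimethylcyclohex-2-en-1-yl acetate, via aluminium alkoxide 8 (not isolated)
Conditions: iBu2AlH (1.1 equiv), CH2Cl2, −78 °C; then pyridine, DMAP, Ac2O (4 equiv), −78 to 0 °C
Reagents that add atoms: acetic anhydride, CC(=O)OC(C)=O
Why: This is a 1,2-reduction of the enone followed by acetylation of the aluminium alkoxide in the same flask (reductive acetylation), in which hydride adds to the carbonyl face anti to the C5 bromine (axial attack on the Br-equatorial half-chair, and the only open face of the Br-axial one) as with 5-substituted cyclohexenones such as carvone, setting C1 as R and cis to Br while removing the ketone that could lose HBr by E1cB.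

Step 6
Reactants: 9 (1R,5S)-5-bromo-2-iodo-4,4-dimethylcyclohex-2-en-1-yl acetate; 10 chloroacetaldehyde (anhydrous monomer, freshly distilled from the dried commercial solution)
Product: 12 (1R,5S)-5-bromo-2-[(1S)-2-chloro-1-hydroxyethyl]-4,4-dimethylcyclohex-2-en-1-yl acetate, via alkenylchromium species 11 (not isolated)
Conditions: CrCl2 (3 equiv), ligand B (3.3 equiv), Et3N (3.3 equiv), THF, rt, 1 h; then NiCl2 (2 mol %), 9, 10 (2 equiv), 0 °C to rt; aqueous sodium serinate work-up
Reagents that add atoms: none
Why: In this ligand-controlled asymmetric Nozaki–Hiyama–Kishi coupling zerovalent nickel inserts only into the C–I bond, transmetalation gives alkenylchromium 11 which adds chemoselectively to the aldehyde while the ester, the neopentyl secondary bromide and the primary chloride are inert to divalent chromium at room temperature, and the chiral sulfonamide on chromium selects the aldehyde face that gives the (S)-carbinol.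

Step 7
Reactants: 12 (1R,5S)-5-bromo-2-[(1S)-2-chloro-1-hydroxyethyl]-4,4-dimethylcyclohex-2-en-1-yl acetate
Product: 14 (1R,5S)-5-bromo-2-[(1R)-1-bromo-2-chloroethyl]-4,4-dimethylcyclohex-2-en-1-yl acetate, via alkoxyphosphonium bromide 13 (not isolated)
Conditions: CBr4 (1.5 equiv), PPh3 (1.6 equiv), CH2Cl2, −20 to 0 °C
Reagents that add atoms: tetrabromomethane, BrC(Br)(Br)Br
Why: In this Appel reaction bromide displaces the oxyphosphonium group of 13 by SN2 with inversion, turning (S)-OH into (R)-Br, because the β-chlorine disfavours ionisation and the SN2′ terminus C3 is neopentyl.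

## Compound list
1 | 4,4-dimethylcyclopent-2-en-1-one | O=C1CC(C)(C)C=C1 | starting material
2 | 2-iodo-4,4-dimethylcyclopent-2-en-1-one | O=C1CC(C)(C)C=C1I | intermediate
3 | [(5-iodo-3,3-dimethylcyclopenta-1,4-dien-1-yl)oxy]trimethylsilane | C[Si](C)(C)OC1=CC(C)(C)C=C1I | intermediate
4 | [(2-iodo-4,4-dimethylbicyclo[3.1.0]hex-2-en-1-yl)oxy]trimethylsilane, cis-fused, racemic (one enantiomer drawn) | C[Si](C)(C)O[C@]12C[C@H]1C(C)(C)C=C2I | intermediate
5 | dibromo(ligand A)iron 2-iodo-4,4-dimethylbicyclo[3.1.0]hex-2-en-1-olate (both bicycle enantiomers; the structure does not show the hand of ligand A) | Br[Fe](Br)OC12CC1C(C)(C)C=C2I.c1ccc(cc1)C1COC(=N1)c1cccc(n1)C1=NC(CO1)c1ccccc1 | intermediate (not isolated)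
6 | 4-iodo-2,2-dimethyl-5-oxocyclohex-3-en-1-yl radical | O=C1C[CH]C(C)(C)C=C1I | intermediate (not isolated)
7 | (5S)-5-bromo-2-iodo-4,4-dimethylcyclohex-2-en-1-one | O=C1C[C@H](Br)C(C)(C)C=C1I | intermediate
8 | diisobutylaluminium (1R,5S)-5-bromo-2-iodo-4,4-dimethylcyclohex-2-en-1-olate | CC(C)C[Al](CC(C)C)O[C@@H]1C[C@H](Br)C(C)(C)C=C1I | intermediate (not isolated)
9 | (1R,5S)-5-bromo-2-iodo-4,4-dimethylcyclohex-2-en-1-yl acetate | CC(=O)O[C@@H]1C[C@H](Br)C(C)(C)C=C1I | intermediate
10 | chloroacetaldehyde | O=CCCl | starting material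
11 | chloro(ligand B amide)chromium alkenyl derived from 9 | CC(=O)O[C@@H]1C[C@H](Br)C(C)(C)C=C1[Cr](Cl)N(c1c(C)cccc1C1=N[C@H](CO1)C(C)C)S(C)(=O)=O | intermediate (not isolated)
12 | (1R,5S)-5-bromo-2-[(1S)-2-chloro-1-hydroxyethyl]-4,4-dimethylcyclohex-2-en-1-yl acetate | CC(=O)O[C@@H]1C[C@H](Br)C(C)(C)C=C1[C@H](O)CCl | intermediate
13 | triphenylphosphonium ether of 12, bromide salt | CC(=O)O[C@@H]1C[C@H](Br)C(C)(C)C=C1[C@@H](CCl)O[P+](c1ccccc1)(c1ccccc1)c1ccccc1.[Br-] | intermediate (not isolated)
14 | (1R,5S)-5-bromo-2-[(1R)-1-bromo-2-chloroethyl]-4,4-dimethylcyclohex-2-en-1-yl acetate | CC(=O)O[C@@H]1C[C@H](Br)C(C)(C)C=C1[C@@H](Br)CCl | target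

## Step count and risks
Total steps: 7. Longest linear sequence: 7 (1 to 14).

**Step 4 (the new step).**
- Possible failures: low enantioselectivity of the Fe–Br transfer; cleavage of the outer C1–C6 bond to a bromomethyl cyclopentenone; 3-exo closure of radical 6 onto C3 (a 1,2-vinyl shift to a tertiary radical) if bromine transfer is too slow; loss of HBr from 7.
- The fallback uses known chemistry, sets out from 4 and comes back at 9.
- Methanolysis of 4 (MeOH, catalytic citric acid) gives the free racemic 2-iodo-4,4-dimethylbicyclo[3.1.0]hex-2-en-1-ol F1.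
- Radical ring-opening bromination of the cyclopropanol with (NH4)2Ce(NO3)6 and KBr in MeCN/H2O at 0 °C gives racemic 5-bromo-2-iodo-4,4-dimethylcyclohex-2-en-1-one F2.
- Reagent-controlled reduction with (S)-2-methyl-CBS-oxazaborolidine and BH3·SMe2 makes C1 R in both enantiomers. The racemate therefore becomes two separable diastereomers: the cis alcohol (1R,5S)-5-bromo-2-iodo-4,4-dimethylcyclohex-2-en-1-ol F3 and the trans alcohol (1R,5R)-5-bromo-2-iodo-4,4-dimethylcyclohex-2-en-1-ol F4.
- After chromatography, F3 is acetylated (Ac2O, pyridine, DMAP) to 9. The price is a maximum yield of one half.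

**Step 6.**
- Possible failures: chloroacetaldehyde may oligomerise or be reduced by divalent chromium, and ligand control with this small aldehyde may be modest.
- The fallback sets out from 9 and comes back at 12. It builds the carbinol by reduction instead of addition.
- Stille coupling of 9 with tributyl(1-ethoxyvinyl)stannane (Pd2(dba)3, AsPh3, CuI, DMF, rt) gives (1R,5S)-5-bromo-2-(1-ethoxyvinyl)-4,4-dimethylcyclohex-2-en-1-yl acetate F5.
- N-chlorosuccinimide in THF/H2O at 0 °C chlorinates the enol ether terminus and hydrolyses it to (1R,5S)-5-bromo-2-(chloroacetyl)-4,4-dimethylcyclohex-2-en-1-yl acetate F6.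
- (S)-2-methyl-CBS-oxazaborolidine with catecholborane at −78 °C reduces F6 to 12, with the cyclohexenyl group as the large and CH2Cl as the small substituent.

**Step 7.**
- Possible failures: the C1 acetate can attack the activated Cα through a six-membered acetoxonium ion. This would give retention, acyl migration or C1 bromide.
- The fallback sets out from 7 and comes back at 14. It keeps a non-participating group on the C1 oxygen until the bromide is in place.
- Luche reduction of 7 (NaBH4, CeCl3·7H2O, MeOH, −78 °C) gives (1R,5S)-5-bromo-2-iodo-4,4-dimethylcyclohex-2-en-1-ol F3.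
- TESOTf and 2,6-lutidine give its triethylsilyl ether F7.
- The Ni/Cr coupling of step 6 gives the silyl-protected (S)-chlorohydrin F8.
- CBr4/PPh3 gives the silyl-protected (R)-bromide F9.
- HF·pyridine in THF at 0 °C frees (1R,5S)-5-bromo-2-[(1R)-1-bromo-2-chloroethyl]-4,4-dimethylcyclohex-2-en-1-ol F10.
- Ac2O, 2,6-lutidine and catalytic DMAP at 0 °C give 14.

## Further compounds
F1 | step 4 | 2-iodo-4,4-dimethylbicyclo[3.1.0]hex-2-en-1-ol, cis-fused, racemic (one enantiomer drawn) | O[C@]12C[C@H]1C(C)(C)C=C2I
F2 | step 4 | racemic 5-bromo-2-iodo-4,4-dimethylcyclohex-2-en-1-one | O=C1CC(Br)C(C)(C)C=C1I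
F3 | step 4 | (1R,5S)-5-bromo-2-iodo-4,4-dimethylcyclohex-2-en-1-ol | O[C@@H]1C[C@H](Br)C(C)(C)C=C1I
F4 | step 4 | (1R,5R)-5-bromo-2-iodo-4,4-dimethylcyclohex-2-en-1-ol | O[C@@H]1C[C@@H](Br)C(C)(C)C=C1I
F5 | step 6 | (1R,5S)-5-bromo-2-(1-ethoxyvinyl)-4,4-dimethylcyclohex-2-en-1-yl acetate | CC(=O)O[C@@H]1C[C@H](Br)C(C)(C)C=C1C(=C)OCC
F6 | step 6 | (1R,5S)-5-bromo-2-(chloroacetyl)-4,4-dimethylcyclohex-2-en-1-yl acetate | CC(=O)O[C@@H]1C[C@H](Br)C(C)(C)C=C1C(=O)CCl
F7 | step 7 | {[(1R,5S)-5-bromo-2-iodo-4,4-dimethylcyclohex-2-en-1-yl]oxy}triethylsilane | CC[Si](CC)(CC)O[C@@H]1C[C@H](Br)C(C)(C)C=C1I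
F8 | step 7 | (1S)-1-{(4S,6R)-4-bromo-3,3-dimethyl-6-[(triethylsilyl)oxy]cyclohex-1-en-1-yl}-2-chloroethanol | CC[Si](CC)(CC)O[C@@H]1C[C@H](Br)C(C)(C)C=C1[C@H](O)CCl
F9 | step 7 | {[(1R,5S)-5-bromo-2-[(1R)-1-bromo-2-chloroethyl]-4,4-dimethylcyclohex-2-en-1-yl]oxy}triethylsilane | CC[Si](CC)(CC)O[C@@H]1C[C@H](Br)C(C)(C)C=C1[C@@H](Br)CCl
F10 | step 7 | (1R,5S)-5-bromo-2-[(1R)-1-bromo-2-chloroethyl]-4,4-dimethylcyclohex-2-en-1-ol | O[C@@H]1C[C@H](Br)C(C)(C)C=C1[C@@H](Br)CCl
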